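**Retrosynthetic overview**
1. Target 15 ⇐ bridged cyclopropyl δ-lactone 14, by cationic cyclopropylcarbinyl→homoallyl ring expansion with 1,3-acyloxy shift (cyclohexane → cycloheptene and δ- → γ-lactone in one event).
2. 14 ⇐ diazopyruvate 12 (tether-directed intramolecular cyclopropanation, then C11 methylenation); 12 ⇐ tertiary alcohol 10 + oxalyl chloride + TMSCHN2.
3. 10 ⇐ diol 7 + angelic acid 8; 7 ⇐ aldol 5 + MeMgBr (chelation control).
4. 5 ⇐ (R)-5-methylcyclohexenone 1 + 3-oxopropyl acetate 2 (syn aldol, trans to the ring methyl).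
5. Ring order: cyclohexene (bought) → cyclopropane + bridging δ-lactone (step 5) → cycloheptene + cis-fused γ-lactone (step 7).

Atom labels follow the target throughout: ring C1, C5–C10; lactone C11 (α-carbon), C12 (C=O), C13 (=CH2); side chain C2 (O-angelate), C3, C4 (O-acetate); C14 = methyl on C10, C15 = methyl on C5.
Assumption: (R)-5-methylcyclohex-2-en-1-one, 3-oxopropyl acetate and angelic acid are bought as such.

Step 1
Reactants: 1 (5R)-5-methylcyclohex-2-en-1-one; 2 3-oxopropyl acetate
Product: 5 (3S)-3-hydroxy-3-[(1R,6R)-6-methyl-2-oxocyclohex-3-en-1-yl]propyl acetate, via lithium dienolate 3 (not isolated), via triisopropoxytitanium dienolate 4 (not isolated)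
Conditions: LiN(iPr)2, THF, −78 °C; ClTi(OiPr)3, −78 to −40 °C; then 2, −78 °C; aq NH4Cl
Reagents that add atoms: none
Why: Kinetic α'-deprotonation gives the cross-conjugated dienolate, and its titanium derivative undergoes a syn-selective titanium-enolate aldol addition on the face anti to the neighbouring C10 methyl, which sets C1 (trans to the methyl) and the syn C1/C2 relationship.

Step 2
Reactants: 5 (3S)-3-hydroxy-3-[(1R,6R)-6-methyl-2-oxocyclohex-3-en-1-yl]propyl acetate
Product: 7 (3S)-3-hydroxy-3-[(1R,2R,6R)-2-hydroxy-2,6-dimethylcyclohex-3-en-1-yl]propyl acetate, via bromomagnesium aldolate chelate 6 (not isolated)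
Conditions: MeMgBr (3 equiv), CH2Cl2/Et2O, −78 °C; cold aq NH4Cl
Reagents that add atoms: methylmagnesium bromide, C[Mg]Br
Why: Chelation-controlled Grignard 1,2-addition, in which the second equivalent attacks the six-membered magnesium chelate axially and anti to the C1–C10 ring bond (equatorial attack on the ring), so the tertiary hydroxyl is 1,3-syn to the C2 oxygen and cis to the side chain; the ketone reacts far faster than the acetate at −78 °C.

Step 3
Reactants: 7 (3S)-3-hydroxy-3-[(1R,2R,6R)-2-hydroxy-2,6-dimethylcyclohex-3-en-1-yl]propyl acetate; 8 angelic acid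
Product: 10 (1S)-3-(acetyloxy)-1-[(1R,2R,6R)-2-hydroxy-2,6-dimethylcyclohex-3-en-1-yl]propyl (2Z)-2-methylbut-2-enoate, via angelic 2,4,6-trichlorobenzoic anhydride 9 (not isolated)
Conditions: 2,4,6-trichlorobenzoyl chloride, Et3N, toluene, 0 °C to rt; then 7, DMAP, rt
Reagents that add atoms: none
Why: Yamaguchi esterification acylates only the secondary C2 hydroxyl (the tertiary allylic hydroxyl is inert) and at room temperature keeps the Z geometry of the angelate.

Step 4
Reactants: 10 (1S)-3-(acetyloxy)-1-[(1R,2R,6R)-2-hydroxy-2,6-dimethylcyclohex-3-en-1-yl]propyl (2Z)-2-methylbut-2-enoate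
Product: 12 (1R,5R,6R)-6-[(1S)-3-(acetyloxy)-1-{[(2Z)-2-methylbut-2-enoyl]oxy}propyl]-1,5-dimethylcyclohex-2-en-1-yl 3-diazo-2-oxopropanoate, via chlorooxoacetate 11 (not isolated)
Conditions: (COCl)2, pyridine, CH2Cl2, −20 to 0 °C; evaporate; TMSCHN2, THF/MeCN, 0 °C
Reagents that add atoms: oxalyl chloride, O=C(Cl)C(=O)Cl; (trimethylsilyl)diazomethane, C[Si](C)(C)C=[N+]=[N-]
Why: O-acylation of the tertiary alcohol by oxalyl chloride followed by Arndt–Eistert-type diazo ketone formation on the acid chloride (the standard way to alkyl diazopyruvates); no stereocentre is touched.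

Step 5
Reactants: 12 the diazopyruvate ester of 10
Product: 13 cyclopropane-fused α-keto-δ-lactone (C7 bonded to C6 and C8 and bridged to O–C5 through C11(=O)–C12(=O); cyclopropane and lactone bridge cis to the C1 side chain and trans to the C10 methyl)
Conditions: Rh2(OAc)4 (1 mol %), CH2Cl2, rt, slow addition
Reagents that add atoms: none
Why: Intramolecular rhodium-carbene cyclopropanation of an unsaturated α-diazo ketone; the tether from the C5 oxygen can reach only the alkene face on which that oxygen sits, so C6, C7 and C8 are set together, with C11 necessarily endo on C7.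

Step 6
Reactants: 13 cyclopropane-fused α-keto-δ-lactone
Product: 14 cyclopropane-fused α-methylidene-δ-lactone (13 with C11=O replaced by C11=CH2; all stereocentres as in 13)
Conditions: Ph3P=CH2 (from Ph3PCH3Br, KN(SiMe3)2), THF, −78 to 0 °C
Reagents that add atoms: methylenetriphenylphosphorane, C=P(c1ccccc1)(c1ccccc1)c1ccccc1
Why: Wittig methylenation of the non-enolisable, highly electrophilic keto group of the α-keto lactone is much faster than attack on the ester carbonyls; no stereocentre changes.

Step 7
Reactants: 14 cyclopropane-fused α-methylidene-δ-lactone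
Product: 15 (1S)-3-(acetyloxy)-1-[(3aR,6S,7R,8aR)-5,7-dimethyl-3-methylidene-2-oxo-3,3a,6,7,8,8a-hexahydro-2H-cyclohepta[b]furan-6-yl]propyl (2Z)-2-methylbut-2-enoate
Conditions: Sc(OTf)3 (10 mol %), CH2Cl2/(CF3)2CHOH 4:1, −20 to 0 °C
Reagents that add atoms: none
Why: Proposed new method: a Lewis-acid-triggered ring-expanding 1,3-acyloxy shift of a tertiary cyclopropylcarbinyl lactone, in which Sc(OTf)3 ionises the C5–O bond to a tertiary cyclopropylcarbinyl cation/carboxylate ion pair and the carboxylate, held on the endo face by C7, attacks the internal cyclopropane carbon C8 anti to the breaking C6–C8 bond (inversion at C8, C7 untouched), giving the C5=C6 alkene, the seven-membered ring and the cis-fused γ-lactone in one step; return to C5 is reversible, capture at C7 is impossible for the tethered carboxylate and is electronically disfavoured by the acrylate, so the γ-lactone is the only irreversible exit; the closest known reactions are the solvolytic 2-norcaranyl to cyclohept-3-enyl (cyclopropylcarbinyl–homoallyl) ring expansion and allylic ester 1,3-transposition by ion-pair return.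

**Compound list**
1 | (5R)-5-methylcyclohex-2-en-1-one | O=C1C=CC[C@@H](C)C1 | starting material
2 | 3-oxopropyl acetate (3-acetoxypropanal) | CC(=O)OCCC=O | starting material
3 | lithium (3R)-3-methylcyclohexa-1,5-dien-1-olate (kinetic α'-enolate of 1) | [Li]OC1=C[C@H](C)CC=C1 | intermediate (not isolated)
4 | triisopropoxytitanium (3R)-3-methylcyclohexa-1,5-dien-1-olate | CC(C)O[Ti](OC(C)C)(OC(C)C)OC1=C[C@H](C)CC=C1 | intermediate (not isolated)
5 | (3S)-3-hydroxy-3-[(1R,6R)-6-methyl-2-oxocyclohex-3-en-1-yl]propyl acetate | O=C1C=CC[C@@H](C)[C@@H]1[C@@H](O)CCOC(C)=O | intermediate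
6 | bromomagnesium alkoxide of 5 (magnesium chelated between the C2 oxygen and the ketone) | O=C1C=CC[C@@H](C)[C@@H]1[C@@H](O[Mg]Br)CCOC(C)=O | intermediate (not isolated)
7 | (3S)-3-hydroxy-3-[(1R,2R,6R)-2-hydroxy-2,6-dimethylcyclohex-3-en-1-yl]propyl acetate | C[C@@]1(O)C=CC[C@@H](C)[C@@H]1[C@@H](O)CCOC(C)=O | intermediate
8 | angelic acid, (2Z)-2-methylbut-2-enoic acid | C/C=C(/C)C(=O)O | starting material
9 | angelic 2,4,6-trichlorobenzoic anhydride | C/C=C(/C)C(=O)OC(=O)c1c(Cl)cc(Cl)cc1Cl | intermediate (not isolated)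
10 | (1S)-3-(acetyloxy)-1-[(1R,2R,6R)-2-hydroxy-2,6-dimethylcyclohex-3-en-1-yl]propyl (2Z)-2-methylbut-2-enoate | C[C@@]1(O)C=CC[C@@H](C)[C@@H]1[C@@H](OC(=O)/C(C)=C\C)CCOC(C)=O | intermediate
11 | (1R,5R,6R)-6-[(1S)-3-(acetyloxy)-1-{[(2Z)-2-methylbut-2-enoyl]oxy}propyl]-1,5-dimethylcyclohex-2-en-1-yl chloro(oxo)acetate | C[C@@]1(OC(=O)C(=O)Cl)C=CC[C@@H](C)[C@@H]1[C@@H](OC(=O)/C(C)=C\C)CCOC(C)=O | intermediate (not isolated)
12 | (1R,5R,6R)-6-[(1S)-3-(acetyloxy)-1-{[(2Z)-2-methylbut-2-enoyl]oxy}propyl]-1,5-dimethylcyclohex-2-en-1-yl 3-diazo-2-oxopropanoate | C[C@@]1(OC(=O)C(=O)C=[N+]=[N-])C=CC[C@@H](C)[C@@H]1[C@@H](OC(=O)/C(C)=C\C)CCOC(C)=O | intermediate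
13 | cyclopropane-fused α-keto-δ-lactone: six-membered ring C5, C6, C8, C9, C10, C1; cyclopropane C6–C7–C8; lactone C5–O–C12(=O)–C11(=O)–C7; cyclopropane, lactone bridge and C1 side chain on one face, C10 and C5 methyls on the other; H6, H7, H8 all cis | O=C1C(=O)[C@@H]2[C@@H]3C[C@@H](C)[C@H]([C@@H](OC(=O)/C(C)=C\C)CCOC(C)=O)[C@](C)(O1)[C@H]23 | intermediate
14 | cyclopropane-fused α-methylidene-δ-lactone: 13 with C11=CH2 in place of C11=O, same stereochemistry | C=C1[C@@H]2[C@@H]3C[C@@H](C)[C@H]([C@@H](OC(=O)/C(C)=C\C)CCOC(C)=O)[C@](C)(OC1=O)[C@H]23 | intermediate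
15 | (1S)-3-(acetyloxy)-1-[(3aR,6S,7R,8aR)-5,7-dimethyl-3-methylidene-2-oxo-3,3a,6,7,8,8a-hexahydro-2H-cyclohepta[b]furan-6-yl]propyl (2Z)-2-methylbut-2-enoate | C=C1C(=O)O[C@@H]2C[C@@H](C)[C@H]([C@H](CCOC(C)=O)OC(=O)/C(C)=C\C)C(C)=C[C@H]12 | target

**Step count and risks**
Total steps: 7. Longest linear sequence: 7 (1 → 5 → 7 → 10 → 12 → 13 → 14 → 15). No protecting groups are used.

The three steps most likely to fail:

Step 2 (facial control at C5). The C5 oxygen must end up cis to the side chain, because it later delivers the carbene; simple axial attack on the enone would give the other epimer, which leads to the 7,8-bis-epimer of the target. Acetyl migration or attack on the acetate is a lesser risk. The fallback sets out from 5 and comes back at 7, and delivers the C5 oxygen from the C2 oxygen instead of relying on the Grignard face. Methylenation of 5 (Zn, CH2Br2, TiCl4, THF) gives the exocyclic diene alcohol F1. Boc2O/DMAP gives the tert-butyl carbonate F2. Iodocarbonate cyclisation (IBr, toluene, −85 °C) closes the six-membered cyclic iodocarbonate F3 with the C5–O bond 1,3-syn to C2–O. Bu3SnH/AIBN gives the methyl-bearing cyclic carbonate F4. K2CO3/MeOH gives the triol F5 (the acetate is lost as well). AcCl/2,4,6-collidine at −78 °C re-acetylates the primary hydroxyl to give 7.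

Step 5 (cyclopropanation). Risks are carbene side reactions and premature ionisation of the tertiary cyclopropylcarbinyl α-keto ester by the Lewis-acidic rhodium salt. The metal-free fallback sets out from 12 and comes back at 13. Warming 12 in toluene (60 °C) gives, by intramolecular 1,3-dipolar cycloaddition of the diazo ketone to the C6=C8 alkene, the fused 1-pyrazoline F6. Photolysis (350 nm, −20 °C) extrudes N2 and closes the cyclopropane to 13; the tether again fixes face and endo geometry.

Step 7 (the proposed new ring expansion). Risks are E1 loss of a proton from the C5 cation (C15 or C1, the latter threatening C1), and slow opening of the internal cyclopropane bond. The fallback sets out from 14 and comes back at 15, using the known solvolytic version with an external nucleophile. HClO4 (cat.) in aqueous dioxane at rt to 40 °C, under thermodynamic control, effects cyclopropylcarbinyl→homoallyl hydration: water enters at C8 anti to C6 and gives the cis hydroxy acid F7. This is then lactonised conventionally (TsOH cat., CH2Cl2, or EDC) to 15.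

**Further compounds**
F1 | step 2 | exocyclic diene alcohol: 5 with the ring C=O replaced by C=CH2, stereocentres as in 5 | C=C1C=CC[C@@H](C)[C@@H]1[C@@H](O)CCOC(C)=O
F2 | step 2 | tert-butyl carbonate of the secondary hydroxyl of F1 | C=C1C=CC[C@@H](C)[C@@H]1[C@@H](OC(=O)OC(C)(C)C)CCOC(C)=O
F3 | step 2 | six-membered cyclic carbonate joining the C2 oxygen and the C5 oxygen, C5 bearing CH2I, C5–O cis to the side chain | IC[C@@]12C=CC[C@@H](C)[C@@H]1[C@H](CCOC(C)=O)OC(=O)O2
F4 | step 2 | F3 with CH3 in place of CH2I | C[C@@]12C=CC[C@@H](C)[C@@H]1[C@H](CCOC(C)=O)OC(=O)O2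
F5 | step 2 | triol: 7 with the primary acetate cleaved | C[C@@]1(O)C=CC[C@@H](C)[C@@H]1[C@@H](O)CCO
F6 | step 5 | fused 1-pyrazoline: 13 with N=N inserted between C7 and C8, same faces | O=C1C(=O)[C@@H]2N=N[C@@H]3C[C@@H](C)[C@H]([C@@H](OC(=O)/C(C)=C\C)CCOC(C)=O)[C@](C)(O1)[C@H]23
F7 | step 7 | cis hydroxy acid: 15 with the lactone opened to C8–OH and the acrylic acid on C7 | C=C(C(=O)O)[C@H]1C=C(C)[C@@H]([C@H](CCOC(C)=O)OC(=O)/C(C)=C\C)[C@H](C)C[C@H]1O
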